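**Retrosynthetic overview**
- Surinone B (11) is the enol form of 2-(13-phenyltridecanoyl)cyclohexane-1,3-dione. The six-membered dione ring is bought as cyclohexane-1,3-dione (1) and C-acylated at C-2 with a C11 half-ester (step 1).
- Key disconnection: the CH2–CH2 bond C10–C11 of the acyl chain, cut into two primary alkyl radicals. These come from ring-bearing acid 7 and 4-phenylbutanoic acid (8) in a mixed Kolbe electrolysis (anodic decarboxylative radical coupling).
- Enabling feature: C10 and C11 are unbranched, heteroatom-free methylenes inside the (CH2)12 tether, nine CH2 groups from the triketone carbocycle and three carbons from the benzene ring. Both radicals are therefore unstabilised primary ones that couple rather than being oxidised further.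
- The acidic, easily oxidised β-triketone (two ring C=O plus the exocyclic acyl C=O) is carried through the anode step as a temporary isoxazole ring (4-oxo-tetrahydro-1,2-benzoxazole).
- Ring order: carbocycle purchased; isoxazole ring closed (step 2); Kolbe union (step 4); isoxazole ring opened by N–O hydrogenolysis and hydrolysis (step 5). The benzene ring is purchased in 8, so 7 can be crossed with other ω-arylalkanoic acids.

Key step: step 4

Assumption: 11-methoxy-11-oxoundecanoic acid (2) is taken as a catalogue compound; the target has no stereocentre and its exocyclic-enol drawing is one tautomer of the freely equilibrating β-triketone, so no configuration has to be set.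

**Route**

Step 1
Reactants: 1 cyclohexane-1,3-dione; 2 11-methoxy-11-oxoundecanoic acid (monomethyl undecanedioate)
Product: 4 methyl 11-(2,6-dioxocyclohexylidene)-11-hydroxyundecanoate, via enol ester 3 (not isolated)
Conditions: DCC, DMAP, Et3N, CH2Cl2, 0 °C to rt
Reagents that add atoms: none
Why: Carbodiimide activation should O-acylate the dione enol (Steglich-type esterification) and DMAP should then shuttle the acyl group from O to C-2 (Fries-type O-to-C acyl migration), driven by formation of the strongly hydrogen-bonded β-triketone enol, while the remote methyl ester is inert.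

Step 2
Reactants: 4 methyl 11-(2,6-dioxocyclohexylidene)-11-hydroxyundecanoate
Product: 6 methyl 10-(4-oxo-4,5,6,7-tetrahydro-1,2-benzoxazol-3-yl)decanoate, via oxime 5 (not isolated)
Conditions: NH2OH·HCl, NaOAc, EtOH/H2O, reflux
Reagents that add atoms: hydroxylamine hydrochloride, NO.Cl
Why: In this classical isoxazole synthesis from a 1,3-dicarbonyl compound and hydroxylamine, nitrogen should attack the exocyclic acyl carbon (the site at which 2-acyl-1,3-diones condense with amines) and the oxime OH should then close onto a ring carbonyl with loss of water, the buffered medium leaving the methyl ester alone.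

Step 3
Reactants: 6 methyl 10-(4-oxo-4,5,6,7-tetrahydro-1,2-benzoxazol-3-yl)decanoate
Product: 7 10-(4-oxo-4,5,6,7-tetrahydro-1,2-benzoxazol-3-yl)decanoic acid
Conditions: LiOH, THF/H2O, rt; then 1 M HCl
Reagents that add atoms: lithium hydroxide, [Li+].[OH-]
Why: Ester saponification (BAc2) should proceed cleanly because the 3,5-disubstituted isoxazole has no ring C–H and is stable to cold aqueous hydroxide.

Step 4
Reactants: 7 10-(4-oxo-4,5,6,7-tetrahydro-1,2-benzoxazol-3-yl)decanoic acid; 8 4-phenylbutanoic acid
Product: 9 3-(12-phenyldodecyl)-6,7-dihydro-1,2-benzoxazol-4(5H)-one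
Conditions: Pt anode/Pt cathode, undivided cell, constant current (ca. 0.2 A cm−2), KOH (5 mol % of total acid), MeOH, 35–40 °C, 8 in 6-fold excess
Reagents that add atoms: none
Why: Anodic one-electron oxidation of the two carboxylates at smooth platinum gives acyloxy radicals that lose CO2 within the adsorbed carboxylate layer, and the resulting primary radicals (the 9-(4-oxo-tetrahydrobenzoxazol-3-yl)nonyl radical from 7 and the 3-phenylpropyl radical from 8) combine to form the C10–C11 bond of the chain. The closest known reaction type is the mixed (crossed) Kolbe electrolysis of an ω-functionalised alkanoic acid with an excess of a cheap co-acid, the classical way to assemble long-chain fatty acids, which tolerates remote ketones, esters and N-heteroaromatics. No ring is closed and no stereocentre is created. The step needs hetero- over homo-coupling and radical coupling over further oxidation to the cation; the first is secured statistically by the excess of 8, whose hydrocarbon homodimer is removed by chromatography, and the second by both radicals being unbranched primary alkyl radicals without α-heteroatom or α-aryl group, together with high current density in weakly acidic methanol. The isoxazole mask makes the anode step permissible: the free β-triketone is more acidic than the carboxylic acid and would be present as an easily oxidised enolate that disrupts the carboxylate layer, whereas the 4-acylisoxazole is neutral, electron-poor and not reduced at the hydrogen-evolving platinum cathode.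

Step 5
Reactants: 9 3-(12-phenyldodecyl)-6,7-dihydro-1,2-benzoxazol-4(5H)-one
Product: 11 Surinone B, via enaminone 10 (not isolated)
Conditions: H2 (1 atm), Raney Ni, EtOH, rt; filter; then 2 M HCl, EtOH/H2O, reflux
Reagents that add atoms: water, O
Why: Catalytic hydrogenolysis should cleave the weak isoxazole N–O bond to the vinylogous amide 10 (standard unmasking of an isoxazole to a β-amino enone), and aqueous acid should then hydrolyse its exocyclic C–N bond (enaminone hydrolysis) with expulsion of ammonium, the phenyl ring and the saturated chain being untouched at 1 atm and room temperature.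

**Compound list**
1 | cyclohexane-1,3-dione | O=C1CCCC(=O)C1 | starting material
2 | 11-methoxy-11-oxoundecanoic acid (monomethyl undecanedioate) | COC(=O)CCCCCCCCCC(=O)O | starting material
3 | 3-oxocyclohex-1-en-1-yl methyl undecanedioate (enol ester) | COC(=O)CCCCCCCCCC(=O)OC1=CC(=O)CCC1 | intermediate (not isolated)
4 | methyl 11-(2,6-dioxocyclohexylidene)-11-hydroxyundecanoate | O=C1CCCC(=O)C1=C(O)CCCCCCCCCC(=O)OC | intermediate
5 | methyl 11-(hydroxyimino)-11-(2-hydroxy-6-oxocyclohex-1-en-1-yl)undecanoate (oxime) | O=C1CCCC(O)=C1C(=NO)CCCCCCCCCC(=O)OC | intermediate (not isolated)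
6 | methyl 10-(4-oxo-4,5,6,7-tetrahydro-1,2-benzoxazol-3-yl)decanoate | O=C1CCCc2onc(CCCCCCCCCC(=O)OC)c21 | intermediate
7 | 10-(4-oxo-4,5,6,7-tetrahydro-1,2-benzoxazol-3-yl)decanoic acid | O=C1CCCc2onc(CCCCCCCCCC(=O)O)c21 | intermediate
8 | 4-phenylbutanoic acid | OC(=O)CCCc1ccccc1 | starting material
9 | 3-(12-phenyldodecyl)-6,7-dihydro-1,2-benzoxazol-4(5H)-one | O=C1CCCc2onc(CCCCCCCCCCCCc3ccccc3)c21 | intermediate
10 | 2-(1-amino-13-phenyltridecylidene)cyclohexane-1,3-dione (enaminone) | NC(CCCCCCCCCCCCc1ccccc1)=C1C(=O)CCCC1=O | intermediate (not isolated)
11 | Surinone B, 2-(1-hydroxy-13-phenyltridecylidene)cyclohexane-1,3-dione (no stereocentre) | O=C1CCCC(=O)C1=C(O)CCCCCCCCCCCCc1ccccc1 | target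

**Step count**
Total step count: 5. Longest linear sequence: 5 steps (1 and 2 to 11); acid 8 is purchased and enters at step 4.

**Steps most likely to fail**

Step 4 (Kolbe union). The valuable acid 7 may be lost to statistical homo-coupling, the primary radicals may be over-oxidised to cations (ether, alkene and ester by-products), or the heteroaromatic ketone may foul the anode. The fallback sets out from 7 and comes back to the route at 9 without any anodic chemistry. Acid 7 would be esterified with N-hydroxyphthalimide (DIC, cat. DMAP, CH2Cl2) to the redox-active ester 1,3-dioxoisoindolin-2-yl 10-(4-oxo-4,5,6,7-tetrahydro-1,2-benzoxazol-3-yl)decanoate F1. This would be coupled with bis(3-phenylpropyl)zinc F2, prepared from commercial 3-phenylpropylmagnesium bromide and ZnCl2, under NiCl2·glyme and 4,4'-di-tert-butyl-2,2'-bipyridine in THF/DMF at rt. This nickel-catalysed decarboxylative Negishi-type alkyl–alkyl coupling forms the same C10–C11 bond and should give 9.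

Step 5 (unmasking). The N–O hydrogenolysis may run on to over-reduction, or the doubly acyl-stabilised vinylogous amide may hydrolyse sluggishly and incompletely. The fallback sets out from 2 and 8, needs no mask, and comes back to the route at 11. Mixed Kolbe electrolysis of half-ester 2 with excess 8 (same cell and medium as step 4) should give methyl 13-phenyltridecanoate F3. Saponification (LiOH, THF/H2O) would give 13-phenyltridecanoic acid F4. DCC/DMAP/Et3N acylation of 1 with F4 should then pass through 3-oxocyclohex-1-en-1-yl 13-phenyltridecanoate F5 and rearrange in the flask to 11.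

Step 2 (isoxazole closure). The condensation may go with the wrong regiochemistry (nitrogen attacking a ring carbonyl), or hydroxylamine may attack the methyl ester. The fallback sets out from 1 and comes back to the route at 6 by a regiochemically unambiguous nitrile oxide cycloaddition. Dione 1 and pyrrolidine (toluene, Dean–Stark) would give 3-(pyrrolidin-1-yl)cyclohex-2-en-1-one F6. Commercial methyl 11-bromoundecanoate and NaNO2 in DMF (Kornblum nitrite displacement) would give methyl 11-nitroundecanoate F7. Dehydration of F7 with Boc2O and catalytic DMAP in MeCN in the presence of F6 would generate methyl 10-cyanodecanoate N-oxide F8. Its [3+2] cycloaddition to the enamine double bond, with carbon bonding to the enamine β-carbon, would give methyl 10-[4-oxo-7a-(pyrrolidin-1-yl)-3a,4,5,6,7,7a-hexahydro-1,2-benzoxazol-3-yl]decanoate F9 (racemic, cis-fused). F9 should lose pyrrolidine spontaneously to give 6.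

**Further compounds**
F1 | step 4 | 1,3-dioxoisoindolin-2-yl 10-(4-oxo-4,5,6,7-tetrahydro-1,2-benzoxazol-3-yl)decanoate | O=C1CCCc2onc(CCCCCCCCCC(=O)ON3C(=O)c4ccccc4C3=O)c21
F2 | step 4 | bis(3-phenylpropyl)zinc | C(CCc1ccccc1)[Zn]CCCc1ccccc1
F3 | step 5 | methyl 13-phenyltridecanoate | COC(=O)CCCCCCCCCCCCc1ccccc1
F4 | step 5 | 13-phenyltridecanoic acid | OC(=O)CCCCCCCCCCCCc1ccccc1
F5 | step 5 | 3-oxocyclohex-1-en-1-yl 13-phenyltridecanoate | O=C1C=C(OC(=O)CCCCCCCCCCCCc2ccccc2)CCC1
F6 | step 2 | 3-(pyrrolidin-1-yl)cyclohex-2-en-1-one | O=C1C=C(N2CCCC2)CCC1
F7 | step 2 | methyl 11-nitroundecanoate | COC(=O)CCCCCCCCCC[N+](=O)[O-]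
F8 | step 2 | methyl 10-cyanodecanoate N-oxide | COC(=O)CCCCCCCCCC#[N+][O-]
F9 | step 2 | methyl 10-[4-oxo-7a-(pyrrolidin-1-yl)-3a,4,5,6,7,7a-hexahydro-1,2-benzoxazol-3-yl]decanoate (racemic, cis-fused) | COC(=O)CCCCCCCCCC1=NOC2(N3CCCC3)CCCC(=O)C12
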